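**Assumption:** the target is taken exactly as drawn (3aS,5S,8R,11aR; 6Z,10E; side chain 2Z). Positions are discussed in germacrane numbering: C12 lactone carbonyl, C13 exocyclic CH2, C6 lactone carbinol, C7 ring fusion, C9 acyloxy carbon, C2 free carbinol, C1=C10 (Z), C4=C5 (E).

## Retrosynthetic overview

1. Target 34 ⇐ global desilylation of 33 ⇐ ring-closing metathesis of triene ester 32, closing the ten-membered ring at the Z C1=C10 olefin (last ring).
2. 32 ⇐ Mitsunobu esterification of the (9R)-alcohol 31 with Z-acid 28; the inversion gives 9S.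
3. γ-Lactone 31 (second ring) ⇐ translactonisation of δ-lactone 30 ⇐ key step: intermolecular zinc Barbier carbonyl allylation forming C6–C7 between enal 11 (C1–C6) and bromolactone 21 (C7–C14).
4. 21 (first ring; the six-membered lactone locks the allyl geometry and relays C9 → C7) ⇐ methacrolein by Keck allylation, esterification and metathesis; 11 ⇐ (R)-epichlorohydrin (sets C2) by alkyne carboalumination; 28 ⇐ crotonaldehyde.
5. Ring order: six-membered δ-lactone → five-membered γ-lactone → ten-membered carbocycle.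

## Route

**Fragment 11 (C1–C6)**

Step 1
Reactants: 1 (R)-epichlorohydrin; 2 ethynyltrimethylsilane
Product: 4 (R)-1-chloro-5-(trimethylsilyl)pent-4-yn-2-ol, via lithium (trimethylsilyl)acetylide 3 (not isolated)
Conditions: 2, n-BuLi, THF, −78 °C; BF3·OEt2; then 1, −78 °C; H2O
Reagents that add atoms: none
Why: BF3-assisted epoxide opening by a lithium acetylide (Yamaguchi–Hirao alkynylation) occurs only at the unsubstituted epoxide carbon, so the chiral-pool stereocentre (future C2) is carried over untouched.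

Step 2
Reactants: 4
Product: 6 (R)-6-(trimethylsilyl)hex-1-en-5-yn-3-ol, via alkynyl epoxide 5 (not isolated)
Conditions: Me3S+ I− (4 equiv), n-BuLi (3.9 equiv), THF, −20 °C → rt; H2O
Reagents that add atoms: trimethylsulfonium iodide, C[S+](C)C.[I-]
Why: The alkoxide closes to the terminal epoxide, which dimethylsulfonium methylide opens at CH2 and then loses Me2S (Corey–Chaykovsky-type one-carbon homologation of an epoxide to an allylic alcohol), without touching the carbinol centre (R).

Step 3
Reactants: 6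
Product: 7 (R)-tert-butyldimethyl{[6-(trimethylsilyl)hex-1-en-5-yn-3-yl]oxy}silane
Conditions: TBSCl, imidazole, DMF, rt
Reagents that add atoms: tert-butyldimethylsilyl chloride (TBSCl), CC(C)(C)[Si](C)(C)Cl
Why: Standard silylation of a secondary alcohol; this TBS ether survives every later step up to the final fluoride treatment.

Step 4
Reactants: 7
Product: 8 (R)-tert-butyl(hex-1-en-5-yn-3-yloxy)dimethylsilane
Conditions: K2CO3 (0.2 equiv), MeOH, rt
Reagents that add atoms: none
Why: Base-catalysed methanolysis (protodesilylation) cleaves only the C(sp)–Si bond and leaves the silyl ether intact.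

Step 5
Reactants: 8
Product: 10 (2E,5R)-5-(tert-butyldimethylsilyloxy)-3-methylhepta-2,6-dien-1-ol, via alkenyldimethylalane 9 (not isolated)
Conditions: Me3Al (2.5 equiv), Cp2ZrCl2 (0.25 equiv), CH2Cl2, 0 °C → rt; then n-BuLi, THF, −78 °C; (CH2O)n, → rt; aq. potassium sodium tartrate
Reagents that add atoms: trimethylaluminium, C[Al](C)C; paraformaldehyde (as formaldehyde), C=O
Why: Negishi zirconium-catalysed carboalumination adds Me–Al syn across the terminal alkyne with Al on the terminal carbon, and the alkenylalanate is hydroxymethylated with retention, which fixes the E-trisubstituted C4=C5 olefin.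

Step 6
Reactants: 10
Product: 11 (2E,5R)-5-(tert-butyldimethylsilyloxy)-3-methylhepta-2,6-dienal
Conditions: MnO2 (15 equiv), CH2Cl2, rt
Reagents that add atoms: none
Why: MnO2 oxidises the allylic alcohol selectively to the enal without E/Z isomerisation or over-oxidation.

**Fragment 21 (C7–C14)**

Step 7
Reactants: 12 methacrolein; 13 allyltributylstannane
Product: 14 (R)-2-methylhexa-1,5-dien-3-ol
Conditions: (R)-BINOL (10 mol%), Ti(OiPr)4 (10 mol%), 4 Å MS, CH2Cl2, −20 °C; aq. NaHCO3
Reagents that add atoms: none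
Why: Keck catalytic asymmetric allylation; the (R)-BINOL–titanium Lewis acid directs allyl transfer to one aldehyde face to give the (R)-carbinol, deliberately the C9 epimer of the target because this centre is inverted in step 20.

Step 8
Reactants: 15 ethyl 2-(hydroxymethyl)acrylate
Product: 16 ethyl 2-[(tert-butyldimethylsilyloxy)methyl]acrylate
Conditions: TBSCl, imidazole, CH2Cl2, 0 °C → rt
Reagents that add atoms: tert-butyldimethylsilyl chloride (TBSCl), CC(C)(C)[Si](C)(C)Cl
Why: Silylation of the primary allylic alcohol prevents self-esterification and masks the future bromomethyl carbon during the metathesis.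

Step 9
Reactants: 16
Product: 17 2-[(tert-butyldimethylsilyloxy)methyl]acrylic acid
Conditions: LiOH·H2O, THF/H2O, 0 °C → rt; cold 0.5 M HCl to pH 4
Reagents that add atoms: lithium hydroxide, [Li+].[OH-]
Why: Saponification of the ethyl ester proceeds under conditions that leave the primary TBS ether intact.

Step 10
Reactants: 14; 17
Product: 18 (R)-2-methylhexa-1,5-dien-3-yl 2-[(tert-butyldimethylsilyloxy)methyl]acrylate
Conditions: DCC, DMAP (5 mol%), CH2Cl2, 0 °C → rt
Reagents that add atoms: none
Why: Steglich esterification acylates the secondary alcohol at oxygen, so the carbinol configuration is retained.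

Step 11
Reactants: 18
Product: 19 (R)-3-[(tert-butyldimethylsilyloxy)methyl]-6-(prop-1-en-2-yl)-5,6-dihydro-2H-pyran-2-one
Conditions: second-generation Grubbs catalyst RuCl2(=CHPh)(H2IMes)(PCy3) (5 mol%), CH2Cl2 (5 mM), 40 °C
Reagents that add atoms: none
Why: Ring-closing metathesis; the carbene loads on the allyl terminus and closes onto the acrylate to give the six-membered lactone, the only unstrained ring available (the alternatives are a cyclobutene or a tetrasubstituted butenolide).

Step 12
Reactants: 19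
Product: 20 (R)-3-(hydroxymethyl)-6-(prop-1-en-2-yl)-5,6-dihydro-2H-pyran-2-one
Conditions: HF·pyridine, THF, 0 °C → rt
Reagents that add atoms: none
Why: Buffered fluoride removes the primary silyl ether without opening the unsaturated lactone or adding to it.

Step 13
Reactants: 20
Product: 21 (R)-3-(bromomethyl)-6-(prop-1-en-2-yl)-5,6-dihydro-2H-pyran-2-one
Conditions: PBr3 (0.4 equiv), Et2O, 0 °C
Reagents that add atoms: phosphorus tribromide, BrP(Br)Br
Why: SN2 bromination of the primary allylic alcohol through its phosphite ester gives the conjugated allylic bromide, which is used promptly.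

**Side-chain acid 28**

Step 14
Reactants: 22 crotonaldehyde
Product: 24 (Z)-2-bromobut-2-enal, via 2,3-dibromobutanal 23 (not isolated)
Conditions: Br2, CH2Cl2, 0 °C; then Et3N, 0 °C → rt
Reagents that add atoms: bromine, BrBr
Why: Bromine addition followed by amine-induced loss of HBr from the α-position gives the thermodynamically preferred (Z)-2-bromoenal, with Br cis to CH3.

Step 15
Reactants: 24
Product: 25 (Z)-2-bromobut-2-en-1-ol
Conditions: NaBH4, CeCl3·7H2O, MeOH, 0 °C
Reagents that add atoms: none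
Why: Luche reduction is strictly 1,2 and leaves the vinyl bromide and its geometry untouched.

Step 16
Reactants: 25
Product: 26 (Z)-[(2-bromobut-2-en-1-yl)oxy](tert-butyl)dimethylsilane
Conditions: TBSCl, imidazole, CH2Cl2, rt
Reagents that add atoms: tert-butyldimethylsilyl chloride (TBSCl), CC(C)(C)[Si](C)(C)Cl
Why: Silylation removes the acidic proton before the halogen–lithium exchange.

Step 17
Reactants: 26
Product: 28 (Z)-2-[(tert-butyldimethylsilyloxy)methyl]but-2-enoic acid, via alkenyllithium 27 (not isolated)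
Conditions: t-BuLi (2.1 equiv), Et2O, −78 °C; CO2 (g), −78 °C → rt; cold aq. HCl to pH 3
Reagents that add atoms: carbon dioxide, O=C=O
Why: Bromine–lithium exchange and carboxylation of the alkenyllithium are both stereoretentive at −78 °C, so CO2H ends up where Br was, cis to the methyl group (the Z, angelate-type geometry).

**Fragment union and endgame**

Step 18
Reactants: 11; 21
Product: 30 (4S,6R)-4-[(1R,2E,5R)-5-(tert-butyldimethylsilyloxy)-1-hydroxy-3-methylhepta-2,6-dien-1-yl]-3-methylidene-6-(prop-1-en-2-yl)oxan-2-one, via allylzinc bromide 29 (not isolated)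
Conditions: Zn dust (3 equiv), THF/sat. aq. NH4Cl (2:1), 0 °C → rt
Reagents that add atoms: none
Why: Zinc Barbier carbonyl 2-(alkoxycarbonyl)allylation through a chair Zimmerman–Traxler transition state; the ring double bond locks the allylzinc in the E-crotyl-type geometry so C6/C7 form anti (6R,7S), and the aldehyde bonds axially at C7 trans to the pseudo-equatorial isopropenyl group at C9, as in conjugate additions to 6-substituted dihydropyranones.

Step 19
Reactants: 30
Product: 31 (4S,5R)-5-[(1E,4R)-4-(tert-butyldimethylsilyloxy)-2-methylhexa-1,5-dien-1-yl]-4-[(2R)-2-hydroxy-3-methylbut-3-en-1-yl]-3-methylideneoxolan-2-one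
Conditions: DBU (0.2 equiv), CH2Cl2, 0 °C → rt
Reagents that add atoms: none
Why: Base-catalysed translactonisation (intramolecular transesterification); the C6 hydroxyl attacks C12 and the trans-disubstituted five-membered lactone is favoured over the six-membered lactone with an axial substituent, which frees the C9 hydroxyl without touching any stereocentre.

Step 20
Reactants: 31; 28
Product: 32 (2S)-1-{(2R,3S)-2-[(1E,4R)-4-(tert-butyldimethylsilyloxy)-2-methylhexa-1,5-dien-1-yl]-4-methylidene-5-oxooxolan-3-yl}-3-methylbut-3-en-2-yl (2Z)-2-[(tert-butyldimethylsilyloxy)methyl]but-2-enoate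
Conditions: PPh3, DIAD, THF, −20 °C → rt
Reagents that add atoms: none
Why: Mitsunobu esterification; SN2 displacement of the oxyphosphonium by the carboxylate inverts C9 from R to S and avoids acyl activation of the Z-acid, the usual cause of Z → E isomerisation in angelate-type acids.

Step 21
Reactants: 32
Product: 33 (3aS,5S,6Z,8R,10E,11aR)-8-(tert-butyldimethylsilyloxy)-6,10-dimethyl-3-methylidene-2-oxo-2,3,3a,4,5,8,9,11a-octahydrocyclodeca[b]furan-5-yl (2Z)-2-[(tert-butyldimethylsilyloxy)methyl]but-2-enoate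
Conditions: second-generation Grubbs catalyst RuCl2(=CHPh)(H2IMes)(PCy3) (15 mol%, in portions), toluene (1 mM), 80 °C
Reagents that add atoms: none
Why: Ring-closing metathesis; the carbene loads on the monosubstituted C1 vinyl group and closes onto the isopropenyl group, the new trisubstituted C1=C10 olefin forming as the less strained ring-cis (Z) isomer while the C4=C5, exocyclic methylene and side-chain olefins are too hindered to take part.

Step 22
Reactants: 33
Product: 34 (3aS,5S,6Z,8R,10E,11aR)-8-hydroxy-6,10-dimethyl-3-methylidene-2-oxo-2,3,3a,4,5,8,9,11a-octahydrocyclodeca[b]furan-5-yl (2Z)-2-(hydroxymethyl)but-2-enoate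
Conditions: HF·pyridine, pyridine/THF, 0 °C → rt
Reagents that add atoms: none
Why: Buffered fluoride desilylation removes both TBS ethers without conjugate addition to the α-methylene lactone, acyl migration or isomerisation of the Z ester.

## Compound list

1 | (R)-epichlorohydrin | `ClC[C@H]1CO1` | starting material
2 | ethynyltrimethylsilane | `C#C[Si](C)(C)C` | starting material
3 | lithium (trimethylsilyl)acetylide | `[Li]C#C[Si](C)(C)C` | intermediate (not isolated)
4 | (R)-1-chloro-5-(trimethylsilyl)pent-4-yn-2-ol | `ClC[C@H](O)CC#C[Si](C)(C)C` | intermediate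
5 | (R)-trimethyl[3-(oxiran-2-yl)prop-1-yn-1-yl]silane | `C[Si](C)(C)C#CC[C@@H]1CO1` | intermediate (not isolated)
6 | (R)-6-(trimethylsilyl)hex-1-en-5-yn-3-ol | `C=C[C@H](O)CC#C[Si](C)(C)C` | intermediate
7 | (R)-tert-butyldimethyl{[6-(trimethylsilyl)hex-1-en-5-yn-3-yl]oxy}silane | `C=C[C@H](O[Si](C)(C)C(C)(C)C)CC#C[Si](C)(C)C` | intermediate
8 | (R)-tert-butyl(hex-1-en-5-yn-3-yloxy)dimethylsilane | `C=C[C@H](O[Si](C)(C)C(C)(C)C)CC#C` | intermediate
9 | [(1E,4R)-4-(tert-butyldimethylsilyloxy)-2-methylhexa-1,5-dien-1-yl]dimethylalane | `C=C[C@H](O[Si](C)(C)C(C)(C)C)C/C(C)=C/[Al](C)C` | intermediate (not isolated)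
10 | (2E,5R)-5-(tert-butyldimethylsilyloxy)-3-methylhepta-2,6-dien-1-ol | `C=C[C@H](O[Si](C)(C)C(C)(C)C)C/C(C)=C/CO` | intermediate
11 | (2E,5R)-5-(tert-butyldimethylsilyloxy)-3-methylhepta-2,6-dienal | `C=C[C@H](O[Si](C)(C)C(C)(C)C)C/C(C)=C/C=O` | intermediate
12 | methacrolein | `C=C(C)C=O` | starting material
13 | allyltributylstannane | `C=CC[Sn](CCCC)(CCCC)CCCC` | starting material
14 | (R)-2-methylhexa-1,5-dien-3-ol | `C=CC[C@@H](O)C(C)=C` | intermediate
15 | ethyl 2-(hydroxymethyl)acrylate | `C=C(CO)C(=O)OCC` | starting material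
16 | ethyl 2-[(tert-butyldimethylsilyloxy)methyl]acrylate | `C=C(CO[Si](C)(C)C(C)(C)C)C(=O)OCC` | intermediate
17 | 2-[(tert-butyldimethylsilyloxy)methyl]acrylic acid | `C=C(CO[Si](C)(C)C(C)(C)C)C(=O)O` | intermediate
18 | (R)-2-methylhexa-1,5-dien-3-yl 2-[(tert-butyldimethylsilyloxy)methyl]acrylate | `C=CC[C@@H](OC(=O)C(=C)CO[Si](C)(C)C(C)(C)C)C(C)=C` | intermediate
19 | (R)-3-[(tert-butyldimethylsilyloxy)methyl]-6-(prop-1-en-2-yl)-5,6-dihydro-2H-pyran-2-one | `CC(C)(C)[Si](C)(C)OCC1=CC[C@H](C(C)=C)OC1=O` | intermediate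
20 | (R)-3-(hydroxymethyl)-6-(prop-1-en-2-yl)-5,6-dihydro-2H-pyran-2-one | `OCC1=CC[C@H](C(C)=C)OC1=O` | intermediate
21 | (R)-3-(bromomethyl)-6-(prop-1-en-2-yl)-5,6-dihydro-2H-pyran-2-one | `BrCC1=CC[C@H](C(C)=C)OC1=O` | intermediate
22 | crotonaldehyde, (E)-but-2-enal | `C/C=C/C=O` | starting material
23 | (2RS,3SR)-2,3-dibromobutanal (racemic; one enantiomer drawn) | `C[C@@H](Br)[C@@H](Br)C=O` | intermediate (not isolated)
24 | (Z)-2-bromobut-2-enal | `C/C=C(\Br)C=O` | intermediate
25 | (Z)-2-bromobut-2-en-1-ol | `C/C=C(\Br)CO` | intermediate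
26 | (Z)-[(2-bromobut-2-en-1-yl)oxy](tert-butyl)dimethylsilane | `C/C=C(\Br)CO[Si](C)(C)C(C)(C)C` | intermediate
27 | (E)-[1-(tert-butyldimethylsilyloxy)but-2-en-2-yl]lithium (Li cis to CH3) | `C/C=C(\[Li])CO[Si](C)(C)C(C)(C)C` | intermediate (not isolated)
28 | (Z)-2-[(tert-butyldimethylsilyloxy)methyl]but-2-enoic acid | `C/C=C(\C(=O)O)CO[Si](C)(C)C(C)(C)C` | intermediate
29 | {[(6R)-2-oxo-6-(prop-1-en-2-yl)-5,6-dihydro-2H-pyran-3-yl]methyl}zinc bromide | `Br[Zn]CC1=CC[C@H](C(C)=C)OC1=O` | intermediate (not isolated)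
30 | (4S,6R)-4-[(1R,2E,5R)-5-(tert-butyldimethylsilyloxy)-1-hydroxy-3-methylhepta-2,6-dien-1-yl]-3-methylidene-6-(prop-1-en-2-yl)oxan-2-one | `C=C1C(=O)O[C@@H](C(C)=C)C[C@@H]1[C@H](O)/C=C(\C)C[C@@H](O[Si](C)(C)C(C)(C)C)C=C` | intermediate
31 | (4S,5R)-5-[(1E,4R)-4-(tert-butyldimethylsilyloxy)-2-methylhexa-1,5-dien-1-yl]-4-[(2R)-2-hydroxy-3-methylbut-3-en-1-yl]-3-methylideneoxolan-2-one | `C=C1C(=O)O[C@H](/C=C(\C)C[C@@H](O[Si](C)(C)C(C)(C)C)C=C)[C@H]1C[C@@H](O)C(C)=C` | intermediate
32 | (2S)-1-{(2R,3S)-2-[(1E,4R)-4-(tert-butyldimethylsilyloxy)-2-methylhexa-1,5-dien-1-yl]-4-methylidene-5-oxooxolan-3-yl}-3-methylbut-3-en-2-yl (2Z)-2-[(tert-butyldimethylsilyloxy)methyl]but-2-enoate | `C=C1C(=O)O[C@H](/C=C(\C)C[C@@H](O[Si](C)(C)C(C)(C)C)C=C)[C@H]1C[C@H](OC(=O)/C(=C\C)CO[Si](C)(C)C(C)(C)C)C(C)=C` | intermediate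
33 | (3aS,5S,6Z,8R,10E,11aR)-8-(tert-butyldimethylsilyloxy)-6,10-dimethyl-3-methylidene-2-oxo-2,3,3a,4,5,8,9,11a-octahydrocyclodeca[b]furan-5-yl (2Z)-2-[(tert-butyldimethylsilyloxy)methyl]but-2-enoate | `C=C1C(=O)O[C@@H]2/C=C(\C)C[C@@H](O[Si](C)(C)C(C)(C)C)/C=C(/C)[C@@H](OC(=O)/C(=C\C)CO[Si](C)(C)C(C)(C)C)C[C@@H]12` | intermediate
34 | (3aS,5S,6Z,8R,10E,11aR)-8-hydroxy-6,10-dimethyl-3-methylidene-2-oxo-2,3,3a,4,5,8,9,11a-octahydrocyclodeca[b]furan-5-yl (2Z)-2-(hydroxymethyl)but-2-enoate | `C=C1C(=O)O[C@@H]2/C=C(\C)C[C@@H](O)/C=C(/C)[C@@H](OC(=O)/C(=C\C)CO)C[C@@H]12` | target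

## Step count and risks

Total steps: 22. Longest linear sequence: 11 steps (steps 1–6, then 18–22; the branch from 15 through steps 8–13 and 18–22 is equally long).

**Most likely to fail, 1: step 21 (ten-membered ring-closing metathesis).** Forming a trisubstituted olefin in a strained ten-membered ring between two oxygenated allylic carbons can stall, dimerise or give some ring-trans isomer. Fallback: set out from 31 and cyclise before acylation. The free (R)-allylic hydroxyl next to the isopropenyl group assists the ruthenium carbene and removes the bulk of the ester, so metathesis of 31 (same catalyst, toluene, 80 °C, 1 mM) gives the macrocyclic alcohol F1. Mitsunobu esterification of F1 with 28 (PPh3, DIAD, THF) then inverts C9 on the ring and comes back to the route at 33.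

**Most likely to fail, 2: step 18 (Barbier union).** The 1,3-relay from C9 to C7 in the six-membered allylzinc and the reactivity of the β,β-disubstituted enal in the aqueous medium are the least precedented points. Fallback: set out from 21 and convert it by copper-catalysed borylation (B2pin2, CuCl 10 mol%, KOAc, DMF, rt) into the pinacol allylboronate F2. Thermal allylboration of 11 with F2 (toluene, 80 °C, or Sc(OTf)3 5 mol% at 0 °C) goes through a tighter boron-centred chair with the same locked geometry. Hydrolytic work-up comes back to the route at 30.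

**Most likely to fail, 3: step 20 (Mitsunobu inversion at an allylic carbinol).** SN2' attack or elimination could compete with clean inversion. Fallback: set out from 31 and oxidise it (Dess–Martin periodinane, NaHCO3, CH2Cl2) to the isopropenyl ketone F3. Reagent-controlled reduction ((R)-2-methyl-CBS-oxazaborolidine, catecholborane, toluene, −78 °C) gives the (S)-alcohol F4. Yamaguchi esterification of F4 with 28 (2,4,6-trichlorobenzoyl chloride, Et3N, then DMAP, toluene, 0 °C) comes back to the route at 32.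

## Further compounds

F1 | step 21 | (3aS,5R,6Z,8R,10E,11aR)-8-(tert-butyldimethylsilyloxy)-5-hydroxy-6,10-dimethyl-3-methylidene-3a,4,5,8,9,11a-hexahydrocyclodeca[b]furan-2(3H)-one | `C=C1C(=O)O[C@@H]2/C=C(\C)C[C@@H](O[Si](C)(C)C(C)(C)C)/C=C(/C)[C@H](O)C[C@@H]12`
F2 | step 18 | (R)-6-(prop-1-en-2-yl)-3-[(4,4,5,5-tetramethyl-1,3,2-dioxaborolan-2-yl)methyl]-5,6-dihydro-2H-pyran-2-one | `CC1(C)OB(CC2=CC[C@H](C(C)=C)OC2=O)OC1(C)C`
F3 | step 20 | (4S,5R)-5-[(1E,4R)-4-(tert-butyldimethylsilyloxy)-2-methylhexa-1,5-dien-1-yl]-4-(3-methyl-2-oxobut-3-en-1-yl)-3-methylideneoxolan-2-one | `C=C1C(=O)O[C@H](/C=C(\C)C[C@@H](O[Si](C)(C)C(C)(C)C)C=C)[C@H]1CC(=O)C(C)=C`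
F4 | step 20 | (4S,5R)-5-[(1E,4R)-4-(tert-butyldimethylsilyloxy)-2-methylhexa-1,5-dien-1-yl]-4-[(2S)-2-hydroxy-3-methylbut-3-en-1-yl]-3-methylideneoxolan-2-one | `C=C1C(=O)O[C@H](/C=C(\C)C[C@@H](O[Si](C)(C)C(C)(C)C)C=C)[C@H]1C[C@H](O)C(C)=C`
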